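**Retrosynthetic overview**

1. The C3–O ester bond is cut last (bicycle numbering: C1 methyl-bearing oxirane carbon, C2 carbonyl, C3 acyloxy carbon, C4 isopropenyl carbon, C6 oxirane CH), giving a hydroxy epoxy ketone and a diester acid made from prenyl tiglate by allylic oxidation.
2. Key disconnection: the C1–C6 bond, which is both the C–C edge of the oxirane and a bond of the cyclohexanone; both rings close in one operation from an acyclic 6-chloro-5-oxoheptanal through an acyl-stabilised sulfonium ylide.
3. Enabling feature: C1 is a fully substituted oxirane carbon alpha to the C2 ketone, so it can be a stabilised ylide carbon, and C6 is an oxirane CH at the aldehyde oxidation level five atoms away; the alpha,beta-epoxy ketone is a glycidic (Darzens-type) retron embedded in the six-membered ring.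
4. The acyclic precursor comes from a delta-lactone by acylation of 1-chloroethyllithium and oxidation; C4 is set by asymmetric conjugate addition of an isopropenyl group to 5,6-dihydro-2H-pyran-2-one and C3 by trans-selective enolate hydroxylation.
5. Ring order: delta-lactone (temporary ring that relays C4 to C3), opened, then cyclohexanone (C–C), then oxirane (C–O).

Key step: step 6

Remark: compounds 8 to 13 are carried as mixtures of epimers at the halogen- or sulfur-bearing carbon (8 also at the lactol carbon, 9 partly as its cyclic hemiketal); this centre becomes planar in ylide 13, so their SMILES leave it undefined.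
Assumption: (S)-BINAP is assumed to give the (S)-lactone 3, by analogy with the facial sense usual for cyclic enones and enoates; if the opposite sense is found, (R)-BINAP is used.

**Route**

Step 1
Reactants: 1 5,6-dihydro-2H-pyran-2-one; 2 potassium trifluoro(prop-1-en-2-yl)borate
Product: 3 (S)-4-(prop-1-en-2-yl)tetrahydro-2H-pyran-2-one
Conditions: [Rh(cod)2]BF4 (3 mol %), (S)-BINAP (3.3 mol %), 2 (2 equiv), toluene/H2O 10:1, 100 °C
Reagents that add atoms: none
Why: Hayashi–Miyaura reaction, in which the alkenylrhodium–BINAP species adds to one enantioface of the unsaturated lactone and water protonates the rhodium enolate, which should set C4 as (S).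

Step 2
Reactants: 3 (S)-4-(prop-1-en-2-yl)tetrahydro-2H-pyran-2-one
Product: 5 (3R,4R)-3-hydroxy-4-(prop-1-en-2-yl)tetrahydro-2H-pyran-2-one, via potassium enolate 4 (not isolated)
Conditions: KN(SiMe3)2 (1.1 equiv), THF, −78 °C; 2-(phenylsulfonyl)-3-phenyloxaziridine (1.3 equiv), −78 °C; AcOH
Reagents that add atoms: 2-(phenylsulfonyl)-3-phenyloxaziridine, O=S(=O)(c1ccccc1)N1OC1c1ccccc1
Why: Enolate hydroxylation by an N-sulfonyloxaziridine, in which the oxidant should approach the half-chair lactone enolate anti to the adjacent C4 isopropenyl group and so set C3 trans to C4.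

Step 3
Reactants: 5 (3R,4R)-3-hydroxy-4-(prop-1-en-2-yl)tetrahydro-2H-pyran-2-one
Product: 6 (3R,4R)-3-[(tert-butyldimethylsilyl)oxy]-4-(prop-1-en-2-yl)tetrahydro-2H-pyran-2-one
Conditions: TBSOTf (1.3 equiv), 2,6-lutidine (2 equiv), CH2Cl2, 0 °C
Reagents that add atoms: tert-butyldimethylsilyl trifluoromethanesulfonate, CC(C)(C)[Si](C)(C)OS(=O)(=O)C(F)(F)F
Why: Silylation of a hindered secondary alcohol with a silyl triflate and a hindered pyridine base; no stereocentre is touched.

Step 4
Reactants: 6 (3R,4R)-3-[(tert-butyldimethylsilyl)oxy]-4-(prop-1-en-2-yl)tetrahydro-2H-pyran-2-one; 7 1-bromo-1-chloroethane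
Product: 9 (4R,5R)-4-[(tert-butyldimethylsilyl)oxy]-2-chloro-7-hydroxy-5-(prop-1-en-2-yl)heptan-3-one, via lithium lactolate 8 (not isolated)
Conditions: 7 (2.5 equiv), n-BuLi (2.3 equiv, added slowly to 6 + 7), THF/Et2O, −100 °C; AcOH, −100 °C → 23 °C
Reagents that add atoms: none
Why: Barbier-type carbenoid acylation, in which bromine–lithium exchange gives 1-chloroethyllithium beside the lactone, the tetrahedral lactolate stops the reaction at single addition, and cold protonation prevents oxirane closure onto the C–Cl bond; the two existing stereocentres are not touched.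

Step 5
Reactants: 9 (4R,5R)-4-[(tert-butyldimethylsilyl)oxy]-2-chloro-7-hydroxy-5-(prop-1-en-2-yl)heptan-3-one
Product: 10 (3R,4R)-4-[(tert-butyldimethylsilyl)oxy]-6-chloro-5-oxo-3-(prop-1-en-2-yl)heptanal
Conditions: DMP (1,1,1-triacetoxy-1,1-dihydro-1,2-benziodoxol-3(1H)-one, 1.3 equiv), CH2Cl2, 0 → 23 °C
Reagents that add atoms: none
Why: Dess–Martin oxidation of the primary alcohol through the open-chain tautomer (the tertiary hemiketal cannot be oxidised) under non-basic conditions that should leave the alpha-chloro ketone and the silyloxy-bearing stereocentre intact.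

Step 6
Reactants: 10 (3R,4R)-4-[(tert-butyldimethylsilyl)oxy]-6-chloro-5-oxo-3-(prop-1-en-2-yl)heptanal
Product: 15 (1S,3R,4R,6S)-3-[(tert-butyldimethylsilyl)oxy]-1-methyl-4-(prop-1-en-2-yl)-7-oxabicyclo[4.1.0]heptan-2-one, via iodo ketone 11 (not isolated), via sulfonium iodide 12 (not isolated), via sulfonium ylide 13 (not isolated), via betaine 14 (not isolated)
Conditions: NaI (1.2 equiv), tetrahydrothiophene (3 equiv), MeCN, 23 °C, dark; then K2CO3 (3 equiv), 0 → 23 °C
Reagents that add atoms: none
Why: Proposed new method: Finkelstein exchange and S-alkylation of tetrahydrothiophene should convert the alpha-chloro ketone into beta-keto sulfonium salt 12, carbonate then removes only its C–H (estimated pKa about 9 to 11, far below the aldehyde CH2 and the silyloxy-bearing CH) to give acyl-stabilised ylide 13, the ylide carbon adds to the tethered aldehyde to form the C1–C6 bond, and the alkoxide displaces the sulfide to close the oxirane. The closest known reactions are the Johnson–Corey–Chaykovsky epoxidation of aldehydes by keto-stabilised sulfonium ylides made in the flask from an alpha-halo ketone, a sulfide and a carbonate base, and the Darzens condensation; ring-closing ylide epoxidations onto tethered carbonyl groups are known for non-stabilised ylides, and the new element is the ring-closing use of a keto-stabilised ylide on an omega-formyl alpha-halo ketone to build a carbocycle. The cyclohexanone closes by a 6-(enolendo)-exo-trig addition and the oxirane by a 3-exo-tet SN2 displacement with inversion at C1. Betaine formation from a stabilised ylide is reversible, and only betaine 14, with O− on C6 and S+ on C1 trans-diaxial in a chair that keeps the C3 silyloxy and C4 isopropenyl groups equatorial, can reach the anti-periplanar geometry for closure, so the oxirane oxygen should end up cis to the C3 oxygen and trans to the C4 isopropenyl group, that is (1S,6S); the cis fusion required of a cyclohexane-fused oxirane ties the configuration of the quaternary C1 to that of C6. The step needs the carbon nucleophile to be generated only at C1 in the presence of an enolisable aldehyde and an epimerisable C3–H (plain base would risk aldehyde-enolate C-alkylation, Favorskii rearrangement and C3 epimerisation), and the sulfonium group secures this by making the C1–H so much more acidic than any other C–H that a weak heterogeneous base suffices.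

Step 7
Reactants: 15 (1S,3R,4R,6S)-3-[(tert-butyldimethylsilyl)oxy]-1-methyl-4-(prop-1-en-2-yl)-7-oxabicyclo[4.1.0]heptan-2-one
Product: 16 (1S,3R,4R,6S)-3-hydroxy-1-methyl-4-(prop-1-en-2-yl)-7-oxabicyclo[4.1.0]heptan-2-one
Conditions: HF·pyridine, pyridine, THF, 0 → 23 °C
Reagents that add atoms: none
Why: Fluoride-mediated Si–O cleavage under buffered, weakly acidic conditions, which should avoid base-induced alpha-ketol rearrangement; the ketone-deactivated oxirane should resist opening.

Step 8
Reactants: 17 3-methylbut-2-en-1-ol; 18 (E)-2-methylbut-2-enoyl chloride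
Product: 19 3-methylbut-2-en-1-yl (E)-2-methylbut-2-enoate
Conditions: Et3N (1.5 equiv), DMAP (5 mol %), CH2Cl2, 0 → 23 °C
Reagents that add atoms: none
Why: Acylation of a primary allylic alcohol by an acid chloride; the (E)-geometry of the tigloyl unit is retained.

Step 9
Reactants: 19 3-methylbut-2-en-1-yl (E)-2-methylbut-2-enoate
Product: 20 (E)-3-methyl-4-oxobut-2-en-1-yl (E)-2-methylbut-2-enoate
Conditions: SeO2 (1.1 equiv), 1,4-dioxane, 80 °C
Reagents that add atoms: selenium dioxide (SeO2), O=[Se]=O
Why: Riley oxidation (ene reaction, then [2,3]-sigmatropic shift), which should take place at the electron-rich prenyl alkene rather than the conjugated tiglate alkene and at the (E)-methyl group, setting the (E)-enal.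

Step 10
Reactants: 20 (E)-3-methyl-4-oxobut-2-en-1-yl (E)-2-methylbut-2-enoate
Product: 21 (E)-2-methyl-4-{[(E)-2-methylbut-2-enoyl]oxy}but-2-enoic acid
Conditions: NaClO2, NaH2PO4, 2-methylbut-2-ene, t-BuOH/H2O, 0 → 23 °C
Reagents that add atoms: sodium chlorite (NaClO2), [Na+].[O-]Cl=O
Why: Pinnick oxidation of the enal to the acid with the alkene scavenger consuming HOCl, so that neither alkene geometry nor the ester should be affected.

Step 11
Reactants: 16 (1S,3R,4R,6S)-3-hydroxy-1-methyl-4-(prop-1-en-2-yl)-7-oxabicyclo[4.1.0]heptan-2-one; 21 (E)-2-methyl-4-{[(E)-2-methylbut-2-enoyl]oxy}but-2-enoic acid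
Product: 23 (1S,3R,4R,6S)-1-methyl-2-oxo-4-(prop-1-en-2-yl)-7-oxabicyclo[4.1.0]heptan-3-yl (E)-2-methyl-4-{[(E)-2-methylbut-2-enoyl]oxy}but-2-enoate, via mixed anhydride 22 (not isolated)
Conditions: 21 (1.5 equiv), 2,4,6-trichlorobenzoyl chloride (1.5 equiv), Et3N (3 equiv), THF, 23 °C; then 16, DMAP (2 equiv), toluene, 23 °C
Reagents that add atoms: none
Why: Yamaguchi esterification, in which DMAP attacks the less hindered enoyl carbonyl of the mixed anhydride and the C3–O bond is never broken, so C3 keeps its configuration (the equatorial, trans arrangement is also the thermodynamic one).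

**Compound list**

1 | 5,6-dihydro-2H-pyran-2-one | O=C1OCCC=C1 | starting material
2 | potassium trifluoro(prop-1-en-2-yl)borate | [K+].C=C(C)[B-](F)(F)F | starting material
3 | (S)-4-(prop-1-en-2-yl)tetrahydro-2H-pyran-2-one | C=C(C)[C@H]1CCOC(=O)C1 | intermediate
4 | potassium (S)-4-(prop-1-en-2-yl)-5,6-dihydro-4H-pyran-2-olate (enolate of 3) | C=C(C)[C@H]1CCOC([O-])=C1.[K+] | intermediate
5 | (3R,4R)-3-hydroxy-4-(prop-1-en-2-yl)tetrahydro-2H-pyran-2-one | C=C(C)[C@H]1CCOC(=O)[C@@H]1O | intermediate
6 | (3R,4R)-3-[(tert-butyldimethylsilyl)oxy]-4-(prop-1-en-2-yl)tetrahydro-2H-pyran-2-one | C=C(C)[C@H]1CCOC(=O)[C@@H]1O[Si](C)(C)C(C)(C)C | intermediate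
7 | 1-bromo-1-chloroethane | CC(Cl)Br | starting material
8 | lithium (3R,4R)-3-[(tert-butyldimethylsilyl)oxy]-2-(1-chloroethyl)-4-(prop-1-en-2-yl)tetrahydro-2H-pyran-2-olate | C=C(C)[C@H]1CCOC([O-])(C(C)Cl)[C@@H]1O[Si](C)(C)C(C)(C)C.[Li+] | intermediate
9 | (4R,5R)-4-[(tert-butyldimethylsilyl)oxy]-2-chloro-7-hydroxy-5-(prop-1-en-2-yl)heptan-3-one | C=C(C)[C@H]([C@@H](O[Si](C)(C)C(C)(C)C)C(=O)C(C)Cl)CCO | intermediate
10 | (3R,4R)-4-[(tert-butyldimethylsilyl)oxy]-6-chloro-5-oxo-3-(prop-1-en-2-yl)heptanal | C=C(C)[C@H]([C@@H](O[Si](C)(C)C(C)(C)C)C(=O)C(C)Cl)CC=O | intermediate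
11 | (3R,4R)-4-[(tert-butyldimethylsilyl)oxy]-6-iodo-5-oxo-3-(prop-1-en-2-yl)heptanal | C=C(C)[C@H]([C@@H](O[Si](C)(C)C(C)(C)C)C(=O)C(C)I)CC=O | intermediate
12 | 1-[(4R,5R)-4-[(tert-butyldimethylsilyl)oxy]-3,7-dioxo-5-(prop-1-en-2-yl)heptan-2-yl]tetrahydrothiophen-1-ium iodide | C=C(C)[C@H]([C@@H](O[Si](C)(C)C(C)(C)C)C(=O)C(C)[S+]1CCCC1)CC=O.[I-] | intermediate
13 | (4R,5R)-4-[(tert-butyldimethylsilyl)oxy]-3,7-dioxo-5-(prop-1-en-2-yl)-2-(tetrahydrothiophen-1-ium-1-yl)heptan-2-ide | C=C(C)[C@H]([C@@H](O[Si](C)(C)C(C)(C)C)C(=O)[C-](C)[S+]1CCCC1)CC=O | intermediate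
14 | (2R,3S,5R,6R)-6-[(tert-butyldimethylsilyl)oxy]-2-methyl-3-oxido-5-(prop-1-en-2-yl)-2-(tetrahydrothiophen-1-ium-1-yl)cyclohexan-1-one | C=C(C)[C@H]1C[C@H]([O-])[C@@](C)([S+]2CCCC2)C(=O)[C@@H]1O[Si](C)(C)C(C)(C)C | intermediate
15 | (1S,3R,4R,6S)-3-[(tert-butyldimethylsilyl)oxy]-1-methyl-4-(prop-1-en-2-yl)-7-oxabicyclo[4.1.0]heptan-2-one | C=C(C)[C@H]1C[C@@H]2O[C@]2(C)C(=O)[C@@H]1O[Si](C)(C)C(C)(C)C | intermediate
16 | (1S,3R,4R,6S)-3-hydroxy-1-methyl-4-(prop-1-en-2-yl)-7-oxabicyclo[4.1.0]heptan-2-one | C=C(C)[C@H]1C[C@@H]2O[C@]2(C)C(=O)[C@@H]1O | intermediate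
17 | 3-methylbut-2-en-1-ol | CC(C)=CCO | starting material
18 | (E)-2-methylbut-2-enoyl chloride | ClC(=O)/C(C)=C/C | starting material
19 | 3-methylbut-2-en-1-yl (E)-2-methylbut-2-enoate | CC(C)=CCOC(=O)/C(C)=C/C | intermediate
20 | (E)-3-methyl-4-oxobut-2-en-1-yl (E)-2-methylbut-2-enoate | O=C/C(C)=C/COC(=O)/C(C)=C/C | intermediate
21 | (E)-2-methyl-4-{[(E)-2-methylbut-2-enoyl]oxy}but-2-enoic acid | OC(=O)/C(C)=C/COC(=O)/C(C)=C/C | intermediate
22 | (E)-2-methyl-4-{[(E)-2-methylbut-2-enoyl]oxy}but-2-enoic 2,4,6-trichlorobenzoic anhydride | O=C(OC(=O)/C(C)=C/COC(=O)/C(C)=C/C)c1c(Cl)cc(Cl)cc1Cl | intermediate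
23 | (1S,3R,4R,6S)-1-methyl-2-oxo-4-(prop-1-en-2-yl)-7-oxabicyclo[4.1.0]heptan-3-yl (E)-2-methyl-4-{[(E)-2-methylbut-2-enoyl]oxy}but-2-enoate | C=C(C)[C@H]1C[C@@H]2O[C@]2(C)C(=O)[C@@H]1OC(=O)/C(C)=C/COC(=O)/C(C)=C/C | target

**Step count**

Total steps: 11. Longest linear sequence: 8 steps (steps 1 to 7 and 11, from 1); the side chain takes 3 steps (8 to 10).

**Three steps most likely to fail**

1. Step 6 (proposed new method). What may go wrong: slow S-alkylation at the hindered secondary carbon, proton transfer from the aldehyde CH2 to the ylide followed by C-alkylation to a five-membered ring, or insufficient facial selectivity in the closure. Fallback (known chemistry, oxirane oxygen introduced after the carbocycle): setting out from 10, reductive dechlorination (Zn, AcOH, Et2O, 23 °C) should give (3R,4R)-4-[(tert-butyldimethylsilyl)oxy]-5-oxo-3-(prop-1-en-2-yl)heptanal F1. Intramolecular aldol condensation (KOH, MeOH, 0 → 23 °C) should then give (5R,6R)-6-[(tert-butyldimethylsilyl)oxy]-2-methyl-5-(prop-1-en-2-yl)cyclohex-2-en-1-one F2. Weitz–Scheffer epoxidation (H2O2, NaOH, MeOH, 0 °C) should attack axially, anti to the isopropenyl group, and the route is rejoined at 15.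

2. Step 4. What may go wrong: decomposition of the thermally labile carbenoid before acylation, direct addition of n-BuLi to the lactone, double addition, or oxirane closure of the lactolate on warming. Fallback (known chemistry, chlorine introduced after the carbon skeleton): setting out from 6, EtLi (1.1 equiv, THF, −78 °C; AcOH) should give (4R,5R)-4-[(tert-butyldimethylsilyl)oxy]-7-hydroxy-5-(prop-1-en-2-yl)heptan-3-one F3. Kinetic deprotonation on the ethyl side with silylation (LiN(i-Pr)2 2.3 equiv, Me3SiCl, THF, −78 °C) should give (4R,5R)-4-[(tert-butyldimethylsilyl)oxy]-5-(prop-1-en-2-yl)-3,7-bis[(trimethylsilyl)oxy]hept-2-ene F4. Chlorination of the enol ether (NCS, THF, 0 °C) should give (4R,5R)-4-[(tert-butyldimethylsilyl)oxy]-2-chloro-5-(prop-1-en-2-yl)-7-[(trimethylsilyl)oxy]heptan-3-one F5, and citric acid in MeOH removes the primary silyl ether to rejoin the route at 9.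

3. Step 1. What may go wrong: slow transmetalation or protodeboronation of the 1,1-disubstituted alkenyl boron reagent, hydrolytic opening of the lactone at 100 °C, or weak enantiofacial discrimination. Fallback (resolution in place of asymmetric catalysis): setting out from 1, copper-catalysed conjugate addition of isopropenylmagnesium bromide (CuBr·SMe2 10 mol %, Me3SiCl, THF, −78 °C) should give racemic 4-(prop-1-en-2-yl)tetrahydro-2H-pyran-2-one F6. Enolate hydroxylation under the conditions of step 2 should give the racemic trans-hydroxy lactone rac-(3R,4R)-3-hydroxy-4-(prop-1-en-2-yl)tetrahydro-2H-pyran-2-one F7. Kinetic resolution by lipase-catalysed acetylation (Burkholderia cepacia lipase, vinyl acetate, t-BuOMe, 30 °C) separates the enantiomers as alcohol and acetate. On the assumption that the (3S,4S)-alcohol reacts faster and becomes (3S,4S)-2-oxo-4-(prop-1-en-2-yl)tetrahydro-2H-pyran-3-yl acetate F8, the unreacted alcohol is 5, where the route is rejoined.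

**Further compounds**

F1 | step 6 | (3R,4R)-4-[(tert-butyldimethylsilyl)oxy]-5-oxo-3-(prop-1-en-2-yl)heptanal | C=C(C)[C@H]([C@@H](O[Si](C)(C)C(C)(C)C)C(=O)CC)CC=O
F2 | step 6 | (5R,6R)-6-[(tert-butyldimethylsilyl)oxy]-2-methyl-5-(prop-1-en-2-yl)cyclohex-2-en-1-one | C=C(C)[C@H]1CC=C(C)C(=O)[C@@H]1O[Si](C)(C)C(C)(C)C
F3 | step 4 | (4R,5R)-4-[(tert-butyldimethylsilyl)oxy]-7-hydroxy-5-(prop-1-en-2-yl)heptan-3-one | C=C(C)[C@H]([C@@H](O[Si](C)(C)C(C)(C)C)C(=O)CC)CCO
F4 | step 4 | (4R,5R)-4-[(tert-butyldimethylsilyl)oxy]-5-(prop-1-en-2-yl)-3,7-bis[(trimethylsilyl)oxy]hept-2-ene | C=C(C)[C@H]([C@@H](O[Si](C)(C)C(C)(C)C)C(O[Si](C)(C)C)=CC)CCO[Si](C)(C)C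
F5 | step 4 | (4R,5R)-4-[(tert-butyldimethylsilyl)oxy]-2-chloro-5-(prop-1-en-2-yl)-7-[(trimethylsilyl)oxy]heptan-3-one | C=C(C)[C@H]([C@@H](O[Si](C)(C)C(C)(C)C)C(=O)C(C)Cl)CCO[Si](C)(C)C
F6 | step 1 | racemic 4-(prop-1-en-2-yl)tetrahydro-2H-pyran-2-one | C=C(C)C1CCOC(=O)C1
F7 | step 1 | rac-(3R,4R)-3-hydroxy-4-(prop-1-en-2-yl)tetrahydro-2H-pyran-2-one (racemate, one enantiomer drawn) | C=C(C)[C@H]1CCOC(=O)[C@@H]1O
F8 | step 1 | (3S,4S)-2-oxo-4-(prop-1-en-2-yl)tetrahydro-2H-pyran-3-yl acetate | C=C(C)[C@@H]1CCOC(=O)[C@H]1OC(C)=O
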